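**Retrosynthetic overview**
1. Target ⇐ C6 acetylation and chemoselective hydrogenation of the C7 isopropenyl group of a 3-angeloyloxy-4,5-epoxygermacra-1(10),11-dien-6-ol.
2. Ten-membered ring ⇐ C6–C7 bond by a proposed chromium-catalysed, ligand-controlled macrocyclising allylation of an acyclic ω-chloro epoxy aldehyde; this sets C6 and C7.
3. C3/C4/C5 ⇐ Sharpless kinetic resolution–epoxidation of a racemic 4-hydroxyfarnesyl-type allylic alcohol; the angelate is installed directly afterwards and carried through.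
4. C15 chain ⇐ α-selective allylbarium addition of an 8-silyloxygeranyl chloride (from geranyl acetate) to a C5 enal (from prenol).
5. Ring order: oxirane first (acyclic stage), then the ten-membered carbocycle.

Assumption: the given SMILES fixes the absolute configuration. In germacrane numbering (C1=C10 alkene, C3 angelate, C4–C5 epoxide, C6 acetate, C7 isopropyl) it is 1(10)E,3R,4R,5R,6S,7R. Acyclic intermediates are numbered as dodecane chains in which C1 is the future C6 and C10 the future C7.

**Step 1**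
Reactants: 1 3-methylbut-2-en-1-ol (prenol)
Product: 2 1-methoxy-4-{[(3-methylbut-2-en-1-yl)oxy]methyl}benzene (prenyl 4-methoxybenzyl ether)
Conditions: NaH, 4-methoxybenzyl chloride, Bu4NI (cat.), THF, 0 °C to rt
Reagents that add atoms: 4-methoxybenzyl chloride COc1ccc(CCl)cc1
Why: Williamson ether synthesis of a primary allylic alkoxide with a benzylic chloride; no stereocentre is involved.

**Step 2**
Reactants: 2 prenyl 4-methoxybenzyl ether
Product: 4 (E)-4-[(4-methoxybenzyl)oxy]-2-methylbut-2-enal, via allylic alcohol 3 (not isolated)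
Conditions: SeO2 (0.3 equiv), t-BuOOH (2 equiv), salicylic acid (0.1 equiv), CH2Cl2, rt; filter; then MnO2 (10 equiv), CH2Cl2, rt
Reagents that add atoms: tert-butyl hydroperoxide CC(C)(C)OO; selenium dioxide O=[Se]=O (oxygen carrier)
Why: Riley allylic oxidation (ene reaction then [2,3]-sigmatropic shift) functionalises the methyl group trans to the CH2O chain to give the (E)-allylic alcohol, which MnO2 oxidises selectively to the (E)-enal.

**Step 3**
Reactants: 5 geranyl acetate
Product: 6 (2E,6E)-8-hydroxy-3,7-dimethylocta-2,6-dien-1-yl acetate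
Conditions: SeO2 (0.1 equiv), t-BuOOH (3 equiv), salicylic acid (0.1 equiv), CH2Cl2, rt
Reagents that add atoms: tert-butyl hydroperoxide CC(C)(C)OO; selenium dioxide O=[Se]=O (oxygen carrier)
Why: Riley allylic oxidation attacks the (E)-methyl of the terminal alkene because the 2,3-alkene is deactivated by the allylic acetate, and the ene/[2,3] pathway gives the (E)-alcohol.

**Step 4**
Reactants: 6 8-hydroxygeranyl acetate
Product: 7 (2E,6E)-8-[(tert-butyldimethylsilyl)oxy]-3,7-dimethylocta-2,6-dien-1-yl acetate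
Conditions: TBSCl, imidazole, DMF, rt
Reagents that add atoms: tert-butyldimethylsilyl chloride CC(C)(C)[Si](C)(C)Cl
Why: Standard silylation of a primary allylic alcohol; no stereocentre is involved.

**Step 5**
Reactants: 7 silyl ether acetate
Product: 8 (2E,6E)-8-[(tert-butyldimethylsilyl)oxy]-3,7-dimethylocta-2,6-dien-1-ol
Conditions: K2CO3 (0.2 equiv), MeOH, rt
Reagents that add atoms: none
Why: Base-catalysed transesterification removes the acetate while the silyl ether is stable to mild methanolic carbonate.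

**Step 6**
Reactants: 8 silyloxy geraniol
Product: 9 tert-butyl{[(2E,6E)-8-chloro-2,6-dimethylocta-2,6-dien-1-yl]oxy}dimethylsilane
Conditions: PPh3, hexachloroacetone, CH2Cl2, −20 to 0 °C
Reagents that add atoms: hexachloroacetone ClC(Cl)(Cl)C(=O)C(Cl)(Cl)Cl
Why: Appel-type chlorination of a primary allylic alcohol proceeds by SN2 on the alkoxyphosphonium ion under neutral conditions, without allylic transposition or loss of alkene geometry.

**Step 7**
Reactants: 9 silyloxygeranyl chloride; 4 (E)-4-[(4-methoxybenzyl)oxy]-2-methylbut-2-enal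
Product: 11 racemic (2E,6E,10E)-12-[(tert-butyldimethylsilyl)oxy]-1-[(4-methoxybenzyl)oxy]-3,7,11-trimethyldodeca-2,6,10-trien-4-ol, via allylbarium chloride 10 (not isolated)
Conditions: BaI2, Li, biphenyl, THF, rt (activated Ba); 9, −78 °C; then 4, −78 °C; H2O
Reagents that add atoms: barium metal [Ba] (made from BaI2 and Li; retained only in 10)
Why: Barbier/Grignard-type 1,2-addition of an allylbarium reagent, which at −78 °C reacts at its unsubstituted α-carbon with retention of the (E)-alkene; the carbinol centre forms racemic and is resolved in step 8.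

**Step 8**
Reactants: 11 racemic trienol
Product: 12 (2R,3R,4R,6E,10E)-12-[(tert-butyldimethylsilyl)oxy]-2,3-epoxy-1-[(4-methoxybenzyl)oxy]-3,7,11-trimethyldodeca-6,10-dien-4-ol
Conditions: Ti(OiPr)4 (0.15 equiv), D-(−)-diisopropyl tartrate (0.2 equiv), t-BuOOH (0.55 equiv), 4 Å MS, CH2Cl2, −20 °C
Reagents that add atoms: tert-butyl hydroperoxide CC(C)(C)OO
Why: Sharpless kinetic resolution: with the D-(−)-tartrate the (4R)-alcohol reacts fast and is epoxidised on the face that gives the (2R,3R) erythro epoxy alcohol (maximum 50 %), while the (4S)-alcohol is left and separated and the homoallylic and remote alkenes are untouched.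

**Step 9**
Reactants: 12 epoxy alcohol; 13 angelic acid [(Z)-2-methylbut-2-enoic acid]
Product: 15 (2R,3R,4R,6E,10E)-12-[(tert-butyldimethylsilyl)oxy]-2,3-epoxy-1-[(4-methoxybenzyl)oxy]-3,7,11-trimethyldodeca-6,10-dien-4-yl (Z)-2-methylbut-2-enoate, via mixed anhydride 14 (not isolated)
Conditions: 13 (2 equiv), 2,4,6-trichlorobenzoyl chloride (2 equiv), Et3N (4 equiv), toluene, rt; then 12, 75 °C (no DMAP)
Reagents that add atoms: 2,4,6-trichlorobenzoyl chloride O=C(Cl)c1c(Cl)cc(Cl)cc1Cl (retained only in 14)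
Why: Yamaguchi esterification through the mixed anhydride acylates the hindered C4 alcohol with retention, and leaving out nucleophilic catalysts avoids addition–elimination isomerisation of the (Z)-angelate to the (E)-tiglate.

**Step 10**
Reactants: 15 silyl ether angelate
Product: 16 (2R,3R,4R,6E,10E)-2,3-epoxy-12-hydroxy-1-[(4-methoxybenzyl)oxy]-3,7,11-trimethyldodeca-6,10-dien-4-yl (Z)-2-methylbut-2-enoate
Conditions: Bu4NF, AcOH (1:1), THF, 0 °C to rt
Reagents that add atoms: none
Why: Fluoride-mediated desilylation of the primary allylic silyl ether; buffering with acetic acid keeps the medium non-basic so the angelate, epoxide and 4-methoxybenzyl ether survive.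

**Step 11**
Reactants: 16 allylic alcohol
Product: 17 (2R,3R,4R,6E,10E)-12-chloro-2,3-epoxy-1-[(4-methoxybenzyl)oxy]-3,7,11-trimethyldodeca-6,10-dien-4-yl (Z)-2-methylbut-2-enoate
Conditions: PPh3, hexachloroacetone, CH2Cl2, −20 to 0 °C
Reagents that add atoms: hexachloroacetone ClC(Cl)(Cl)C(=O)C(Cl)(Cl)Cl
Why: Appel-type chlorination under neutral, low-temperature conditions converts only the primary allylic alcohol by SN2, leaving the epoxide, ester and (E)-alkene geometry intact.

**Step 12**
Reactants: 17 allylic chloride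
Product: 18 (2R,3R,4R,6E,10E)-12-chloro-2,3-epoxy-1-hydroxy-3,7,11-trimethyldodeca-6,10-dien-4-yl (Z)-2-methylbut-2-enoate
Conditions: DDQ, CH2Cl2/pH 7 phosphate buffer (10:1), 0 °C
Reagents that add atoms: none
Why: Oxidative cleavage of the 4-methoxybenzyl ether (benzylic hydride abstraction, then hydrolysis of the oxocarbenium ion) is neutral and leaves the allylic chloride, epoxide and angelate unchanged.

**Step 13**
Reactants: 18 epoxy alcohol
Product: 19 (2S,3R,4R,6E,10E)-12-chloro-2,3-epoxy-3,7,11-trimethyl-1-oxododeca-6,10-dien-4-yl (Z)-2-methylbut-2-enoate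
Conditions: TEMPO (0.1 equiv), PhI(OAc)2 (1.2 equiv), CH2Cl2, rt; used at once
Reagents that add atoms: none
Why: Oxoammonium (TEMPO) oxidation takes the primary alcohol to the aldehyde without over-oxidation or epimerisation of the oxirane carbon (the C2 descriptor changes only through CIP priorities).

**Step 14**
Reactants: 19 chloro epoxy aldehyde
Product: 21 (1(10)E,3R,4R,5R,6S,7R)-4,5-epoxy-6-hydroxygermacra-1(10),11-dien-3-yl (Z)-2-methylbut-2-enoate, via allylchromium species 20 (not isolated)
Conditions: CrCl2 (10 mol %), (S,S)-3,6-di-tert-butyl-1,8-bis(4-isopropyl-4,5-dihydrooxazol-2-yl)-9H-carbazole (12 mol %), i-Pr2NEt (20 mol %), Mn powder (3 equiv), Cp2ZrCl2 (1.2 equiv), LiCl (2 equiv), THF, 25 °C, 19 added by syringe pump over 12 h (final 3 mM); then aq. NaHCO3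
Reagents that add atoms: chromium dichloride Cl[Cr]Cl (retained only in 20)
Why: Proposed new method: divalent chromium, regenerated by Mn, adds oxidatively to the primary allylic chloride to give the ligand-bound allylchromium 20 (trivalent chromium), whose γ-carbon (future C7) adds to the tethered aldehyde through a closed six-membered chair transition state; the six-atom tether holding an (E)-alkene and a trans-epoxide should allow only a cis-fused chair (reached after fast 1,3-metallotropic equilibration of the allyl unit), which gives the 6,7-cis relationship, while Si-face attack on the aldehyde, favoured by the ring-embedded oxirane and to be reinforced by the tridentate carbazole bis(oxazoline) ligand (its enantiomer is used if the facial sense proves mismatched), sets 6S, and Cp2ZrCl2 takes the alkoxide off chromium so the catalyst turns over; the closest known reaction types are the stoichiometric, substrate-controlled macrocyclic Barbier/Nozaki–Hiyama–Kishi allylation of ω-halo epoxy aldehydes and the intermolecular catalytic asymmetric Nozaki–Hiyama–Kishi allylation, a ligand-controlled catalytic closure of a ten-membered carbocycle not having been shown.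

**Step 15**
Reactants: 21 macrocyclic dienol
Product: 22 (1(10)E,3R,4R,5R,6S,7R)-4,5-epoxy-6-hydroxygermacr-1(10)-en-3-yl (Z)-2-methylbut-2-enoate
Conditions: H2 (1 atm), RhCl(PPh3)3 (10 mol %), benzene, rt
Reagents that add atoms: none
Why: Homogeneous hydrogenation with RhCl(PPh3)3 reduces the 1,1-disubstituted isopropenyl alkene much faster than the trisubstituted ring alkene and the trisubstituted conjugated angelate alkene; no stereocentre is made or touched.

**Step 16**
Reactants: 22 macrocyclic alcohol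
Product: 23 (1(10)E,3R,4R,5R,6S,7R)-6-acetoxy-4,5-epoxygermacr-1(10)-en-3-yl (Z)-2-methylbut-2-enoate (target CNP0180504.5)
Conditions: Ac2O, DMAP (cat.), pyridine, rt; chromatography on Et3N-deactivated silica
Reagents that add atoms: acetic anhydride CC(=O)OC(C)=O
Why: DMAP-catalysed acylation of the C6 alcohol proceeds with retention under non-acidic conditions, so the acid-labile epoxygermacrene does not undergo transannular cyclisation.

**Compound list**
1 | 3-methylbut-2-en-1-ol (prenol) | CC(C)=CCO | starting material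
2 | 1-methoxy-4-{[(3-methylbut-2-en-1-yl)oxy]methyl}benzene | COc1ccc(COCC=C(C)C)cc1 | intermediate
3 | (E)-4-[(4-methoxybenzyl)oxy]-2-methylbut-2-en-1-ol | COc1ccc(COC/C=C(\C)CO)cc1 | intermediate (not isolated)
4 | (E)-4-[(4-methoxybenzyl)oxy]-2-methylbut-2-enal | COc1ccc(COC/C=C(\C)C=O)cc1 | intermediate
5 | geranyl acetate [(2E)-3,7-dimethylocta-2,6-dien-1-yl acetate] | CC(C)=CCC/C(C)=C/COC(C)=O | starting material
6 | (2E,6E)-8-hydroxy-3,7-dimethylocta-2,6-dien-1-yl acetate | CC(=O)OC/C=C(\C)CC/C=C(\C)CO | intermediate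
7 | (2E,6E)-8-[(tert-butyldimethylsilyl)oxy]-3,7-dimethylocta-2,6-dien-1-yl acetate | CC(=O)OC/C=C(\C)CC/C=C(\C)CO[Si](C)(C)C(C)(C)C | intermediate
8 | (2E,6E)-8-[(tert-butyldimethylsilyl)oxy]-3,7-dimethylocta-2,6-dien-1-ol | OC/C=C(\C)CC/C=C(\C)CO[Si](C)(C)C(C)(C)C | intermediate
9 | tert-butyl{[(2E,6E)-8-chloro-2,6-dimethylocta-2,6-dien-1-yl]oxy}dimethylsilane | ClC/C=C(\C)CC/C=C(\C)CO[Si](C)(C)C(C)(C)C | intermediate
10 | {(2E,6E)-8-[(tert-butyldimethylsilyl)oxy]-3,7-dimethylocta-2,6-dien-1-yl}barium chloride | Cl[Ba]C/C=C(\C)CC/C=C(\C)CO[Si](C)(C)C(C)(C)C | intermediate (not isolated)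
11 | racemic (2E,6E,10E)-12-[(tert-butyldimethylsilyl)oxy]-1-[(4-methoxybenzyl)oxy]-3,7,11-trimethyldodeca-2,6,10-trien-4-ol | COc1ccc(COC/C=C(\C)C(O)C/C=C(\C)CC/C=C(\C)CO[Si](C)(C)C(C)(C)C)cc1 | intermediate
12 | (2R,3R,4R,6E,10E)-12-[(tert-butyldimethylsilyl)oxy]-2,3-epoxy-1-[(4-methoxybenzyl)oxy]-3,7,11-trimethyldodeca-6,10-dien-4-ol | O[C@H](C/C=C(\C)CC/C=C(\C)CO[Si](C)(C)C(C)(C)C)[C@@]1(C)O[C@@H]1COCc1ccc(OC)cc1 | intermediate
13 | angelic acid [(Z)-2-methylbut-2-enoic acid] | C/C=C(/C)C(O)=O | starting material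
14 | (Z)-2-methylbut-2-enoic 2,4,6-trichlorobenzoic anhydride | C/C=C(/C)C(=O)OC(=O)c1c(Cl)cc(Cl)cc1Cl | intermediate (not isolated)
15 | (2R,3R,4R,6E,10E)-12-[(tert-butyldimethylsilyl)oxy]-2,3-epoxy-1-[(4-methoxybenzyl)oxy]-3,7,11-trimethyldodeca-6,10-dien-4-yl (Z)-2-methylbut-2-enoate | C/C=C(/C)C(=O)O[C@H](C/C=C(\C)CC/C=C(\C)CO[Si](C)(C)C(C)(C)C)[C@@]1(C)O[C@@H]1COCc1ccc(OC)cc1 | intermediate
16 | (2R,3R,4R,6E,10E)-2,3-epoxy-12-hydroxy-1-[(4-methoxybenzyl)oxy]-3,7,11-trimethyldodeca-6,10-dien-4-yl (Z)-2-methylbut-2-enoate | C/C=C(/C)C(=O)O[C@H](C/C=C(\C)CC/C=C(\C)CO)[C@@]1(C)O[C@@H]1COCc1ccc(OC)cc1 | intermediate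
17 | (2R,3R,4R,6E,10E)-12-chloro-2,3-epoxy-1-[(4-methoxybenzyl)oxy]-3,7,11-trimethyldodeca-6,10-dien-4-yl (Z)-2-methylbut-2-enoate | C/C=C(/C)C(=O)O[C@H](C/C=C(\C)CC/C=C(\C)CCl)[C@@]1(C)O[C@@H]1COCc1ccc(OC)cc1 | intermediate
18 | (2R,3R,4R,6E,10E)-12-chloro-2,3-epoxy-1-hydroxy-3,7,11-trimethyldodeca-6,10-dien-4-yl (Z)-2-methylbut-2-enoate | C/C=C(/C)C(=O)O[C@H](C/C=C(\C)CC/C=C(\C)CCl)[C@@]1(C)O[C@@H]1CO | intermediate
19 | (2S,3R,4R,6E,10E)-12-chloro-2,3-epoxy-3,7,11-trimethyl-1-oxododeca-6,10-dien-4-yl (Z)-2-methylbut-2-enoate | C/C=C(/C)C(=O)O[C@H](C/C=C(\C)CC/C=C(\C)CCl)[C@@]1(C)O[C@@H]1C=O | intermediate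
20 | allylchromium species from 19 (trivalent chromium at C12; drawn as the dichloride, chiral ligand not drawn) | C/C=C(/C)C(=O)O[C@H](C/C=C(\C)CC/C=C(\C)C[Cr](Cl)Cl)[C@@]1(C)O[C@@H]1C=O | intermediate (not isolated)
21 | (1(10)E,3R,4R,5R,6S,7R)-4,5-epoxy-6-hydroxygermacra-1(10),11-dien-3-yl (Z)-2-methylbut-2-enoate (ten-membered ring; C7 isopropenyl) | C/C=C(/C)C(=O)O[C@@H]1C/C=C(\C)CC[C@H](C(C)=C)[C@H](O)[C@H]2O[C@@]21C | intermediate
22 | (1(10)E,3R,4R,5R,6S,7R)-4,5-epoxy-6-hydroxygermacr-1(10)-en-3-yl (Z)-2-methylbut-2-enoate (C7 isopropyl) | C/C=C(/C)C(=O)O[C@@H]1C/C=C(\C)CC[C@H](C(C)C)[C@H](O)[C@H]2O[C@@]21C | intermediate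
23 | (1(10)E,3R,4R,5R,6S,7R)-6-acetoxy-4,5-epoxygermacr-1(10)-en-3-yl (Z)-2-methylbut-2-enoate | C/C=C(/C)C(=O)O[C@@H]1C/C=C(\C)CC[C@H](C(C)C)[C@H](OC(C)=O)[C@H]2O[C@@]21C | target

**Totals**
Total step count: 16. Longest linear sequence: 14 steps (5 → 23, steps 3–6 and 7–16); the branch from 1 contributes steps 1–2.

**Three steps most likely to fail**

Step 14 (the proposed macrocyclisation) is the main risk. Oligomerisation can compete with closure of the ten-membered ring. The 6,7-cis/6S outcome rests on a transition-state model and on my recollection of how related stoichiometric closures behave, not on a demonstrated result; the added C3 ester or a mismatched ligand could erode it. The fallback uses known chemistry and a different activation mode. It sets out from 19 and uses palladium-catalysed umpolung allylation: Pd(PPh3)4 (cat.), Et2Zn and K2CO3 in THF/DMA at rt under slow addition. The allylic chloride gives a π-allylpalladium species, which transmetalates to an allylzinc that adds to the aldehyde under macrocyclic substrate control. This is established for ω-chloro epoxy aldehydes of the farnesal type. It comes back to the route at 21 and makes no new compound on the way (none F0).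

Step 7 (allylbarium coupling) may give the γ-adduct or lose (E)-geometry if the barium reagent warms, and activated barium is demanding to prepare. The fallback sets out from 9 and 4 and replaces the allylmetal by a sulfone-stabilised carbanion. PhSO2Na in DMF converts 9 into (2E,6E)-8-[(tert-butyldimethylsilyl)oxy]-3,7-dimethylocta-2,6-dien-1-yl phenyl sulfone F1. Deprotonation with n-BuLi (THF, −78 °C) and addition of 4 gives, by α-attack, (2E,6E,10E)-12-[(tert-butyldimethylsilyl)oxy]-1-[(4-methoxybenzyl)oxy]-3,7,11-trimethyl-5-(phenylsulfonyl)dodeca-2,6,10-trien-4-ol F2 as a diastereomer mixture. Reductive desulfonylation with LiBHEt3 and catalytic PdCl2(dppp) (THF, 0 °C) delivers hydride to the sulfone-bearing terminus of the π-allylpalladium intermediate, keeping the alkene position and geometry. It comes back to the route at 11.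

Step 9 (angeloylation) may be slow on the hindered C4 alcohol, and prolonged heating can isomerise the angelate to the tiglate. The fallback sets out from 12 and builds the (Z)-alkene on the substrate instead of transferring a preformed acyl group. Esterification with 2-[bis(2,2,2-trifluoroethoxy)phosphoryl]propanoic acid (DCC, DMAP, CH2Cl2, 0 °C) gives (2R,3R,4R,6E,10E)-12-[(tert-butyldimethylsilyl)oxy]-2,3-epoxy-1-[(4-methoxybenzyl)oxy]-3,7,11-trimethyldodeca-6,10-dien-4-yl 2-[bis(2,2,2-trifluoroethoxy)phosphoryl]propanoate F3. Still–Gennari olefination (KN(SiMe3)2, 18-crown-6, THF, −78 °C, then acetaldehyde) forms the (Z)-2-methylbut-2-enoate under kinetic control. It comes back to the route at 15.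

**Further compounds**
F1 | step 7 | (2E,6E)-8-[(tert-butyldimethylsilyl)oxy]-3,7-dimethylocta-2,6-dien-1-yl phenyl sulfone | O=S(=O)(C/C=C(\C)CC/C=C(\C)CO[Si](C)(C)C(C)(C)C)c1ccccc1
F2 | step 7 | (2E,6E,10E)-12-[(tert-butyldimethylsilyl)oxy]-1-[(4-methoxybenzyl)oxy]-3,7,11-trimethyl-5-(phenylsulfonyl)dodeca-2,6,10-trien-4-ol (diastereomer mixture) | COc1ccc(COC/C=C(\C)C(O)C(/C=C(\C)CC/C=C(\C)CO[Si](C)(C)C(C)(C)C)S(=O)(=O)c2ccccc2)cc1
F3 | step 9 | (2R,3R,4R,6E,10E)-12-[(tert-butyldimethylsilyl)oxy]-2,3-epoxy-1-[(4-methoxybenzyl)oxy]-3,7,11-trimethyldodeca-6,10-dien-4-yl 2-[bis(2,2,2-trifluoroethoxy)phosphoryl]propanoate (epimers at the phosphonate carbon) | CC(C(=O)O[C@H](C/C=C(\C)CC/C=C(\C)CO[Si](C)(C)C(C)(C)C)[C@@]1(C)O[C@@H]1COCc1ccc(OC)cc1)P(=O)(OCC(F)(F)F)OCC(F)(F)F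
F0 | step 14 | none | none
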